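A ratio follows J through this flask: the rate at which dimerisation uses J over the rate at which attack on Z uses it. That ratio changes as the flask runs: it is the loss constant, a selectivity factor fixed by the dimerisation constant counted for the 2 J of each turn over the attack constant, 5.47, times free J over free Z.

Z 0.050 M; time 2.5 h

- the concentration of J at which the part of the Z that has reacted at 2.5 h is just 70%, in M

- Q is meant together with its Z.Q
- for a step with 2 of a species take k times the square, and two of it per event
- the amount of J is what is sought; it is there from the start
- what has gone from Z into another species counts as reacted, even if it can come back
- run time (flask): 2.5 h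

    2 J → J2 (k1 = 0.52 L mol⁻¹ min⁻¹)
    Z + Q ⇌ Z.Q, settled at all times (K2 = 28 L mol⁻¹)
    Z + Q → L (k3 = 2.0 L mol⁻¹ min⁻¹)
    Z + J → Q + G (k4 = 0.19 L mol⁻¹ min⁻¹)
    J + Q ⇌ J.Q, settled at all times (K5 = 380 L mol⁻¹)

The J charge is the setting to turn by hand. If dimerisation is taken as the loss of J and Q is ignored, the fraction of Z left is one plus run time over the first half-life of J by dimerisation, raised to minus one over the loss constant, and the part wanted then takes 4.66 M of J. But each attack frees Q, whose half-life against the Z charged is 6.93 min, far shorter than the run, so each attack costs 2 Z, and this text's own reckoning commits to 0.167 M, leaving Z.Q and J.Q aside. At that charge the ratio starts at 18.2, well above one, so taking dimerisation as the loss of J holds at the start. The Z charge, the other setting, cancels from this reckoning while Q stays short-lived.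

The forecast gives 0.13 M, less than this reckoning, on the ground that “each G formed also releases Q, which consumes more Z and holds J as J.Q”.

The simulation gives 0.271 M, more than either estimate. At 2.50 h the share of the charged J still free is 2.50%, which is 0.00677 M, while the Z not yet reacted is 0.0150 M. Dimerisation still uses J faster than attack on Z does, and the loss constant puts the ratio, 29.6 at the charge, at 2.47 by then.

The rate constants are invented.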